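The earlier runs and the new flask stem from a simulated flask for an exercise; the scatter is artificial.

The constant to carry here is kJ, the first-order loss constant of J, defined as the rate at which J disappears divided by [J]. In closed, stirred, isothermal flasks D turns into J with X present, and you must rank three recipes at 20 h.

the same everywhere: X 0.0102 M
- cedar: D 0.26 M; temperature 12 °C; run made earlier
- elm: D 1 M; temperature 29 °C; run made earlier
- Thursday's: D 0.51 M; temperature 35 °C; time 20 h
- Sunday's: D 0.51 M; temperature 5 °C; time 20 h
- Monday's: D 0.51 M; temperature 20 °C; time 20 h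

| run | time / h | J / % | D / % |
|---|---|---|---|
| cedar | 6.00 | 19.7 | 78.7 |
| cedar | 10.0 | 29.2 | 70.3 |
| cedar | 15.0 | 39.0 | 57.6 |
| cedar | 25.0 | 55.3 | 41.8 |
| cedar | 50.0 | 63.6 | 23.2 |
| cedar | 72.0 | 69.9 | 16.4 |
| elm | 1.50 | 35.1 | 64.0 |
| elm | 5.00 | 53.0 | 40.0 |
| elm | 8.00 | 49.9 | 38.5 |
| elm | 12.0 | 46.1 | 35.0 |
| elm | 20.0 | 40.6 | 33.5 |
| elm | 25.0 | 34.6 | 31.7 |

(scatter of a reading: 1 percentage point)

- the best flask by amount of J, in percent of the D charged; "all alike" if 1.5 percentage points covers them all (Thursday's / Sunday's / Monday's / all alike)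
- amount of J at the end, in percent of the D charged, Thursday's
- amount of J at the end, in percent of the D charged, Sunday's
- amount of J at the end, in percent of the D charged, Monday's



I take [J] as the concentration that sets the order of the loss, so percentages carry between charges of D. In elm, J falls from 53.0% at 5.00 h to 34.6% at 25.0 h, which gives 0.0213 h⁻¹. In cedar, J plus D falls from 97.1% to 86.3% between 25.0 h and 72.0 h, around a mean J of 62.6%, which gives 0.00367 h⁻¹. A straight line in ln k against temperature puts kJ at 0.00840 h⁻¹ for Monday's, 0.0397 h⁻¹ for Thursday's and 0.00178 h⁻¹ for Sunday's.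

My own reckoning builds the flask in steps. The first readings give D a first-order constant, kD, of 0.0399 h⁻¹ in cedar and 0.298 h⁻¹ in elm. The same line gives kD: 0.605 h⁻¹ for Thursday's, 0.0175 h⁻¹ for Sunday's and 0.103 h⁻¹ for Monday's. Next comes the stall: D in elm still stands at 31.7% at 25.0 h, so I cap the D converted at the remainder of the charge. Last comes the loss, with J aged 20 h minus 1/kD, or 10.0 h on Sunday's, where kD·t stays below one.

| Flask | main step | with stall | with loss of J |
|---|---|---|---|
| Thursday's | >99.9% | 68.3% | 33.0% |
| Sunday's | 29.5% | 29.5% | 29.0% |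
| Monday's | 87.3% | 68.3% | 62.6% |

The forecast, reading “a catalyst that dies and a product that slowly degrades”, names Monday's, with 30% for Thursday's, 24% for Sunday's and 61% for Monday's. Its numbers differ from my last column, though both pick the same flask.

The flasks give Monday's as best, with 29.7% for Thursday's, 23.3% for Sunday's and 61.1% for Monday's.

    J ⇌ L (K = 6.10, k = 0.0690 h⁻¹, Ea = 102 kJ mol⁻¹, ΔH = −20.0 kJ mol⁻¹)
    D ⇌ J + Z (K = 0.800 M, k = 0.660 h⁻¹, Ea = 92.0 kJ mol⁻¹, ΔH = −6.00 kJ mol⁻¹)
    D + X → E (k = 1.90 M⁻¹ h⁻¹, Ea = 59.0 kJ mol⁻¹)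
    (constants at 35 °C)

The main reason for Thursday's low J is the step from J to L: without it J stands at 68.3%, not 29.7%. Two other steps each move Thursday's J by a part, in opposite ways: without the reverse step J is 33.2%, and with X not used up it is 26.9%. Against the 0.00840 h⁻¹ estimated from the readings for Monday's, L grows per unit of J at 0.00914 h⁻¹ in Monday's between 10.0 h and 20.0 h, and, with that flask left on, at 0.00879 h⁻¹ between 20.0 h and 48.0 h.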